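To whoever takes over the bench: carry the survival share from flask to flask, reckoning the fraction of free monomer left and not the fraction made.

| flask | free monomer | transfer agent | pre-initiator | temperature | time | remark |
|---|---|---|---|---|---|---|
| theta | 1.0 M | 0.0300 M | 2 mol% | 5 °C | 1.0 min |  |
| alpha | 1.0 M | 0.0300 M | 2 mol% | 20 °C | 1.0 min |  |
| eta | 1.0 M | 0.0300 M | 2 mol% |  | 1.0 min | at 35 °C until 12 s, from then on at 5 °C |
| zeta | 1.0 M | 0.0300 M | 2 mol% | 35 °C | 1.0 min |  |

- the flask that comes out highest in amount of monomer in chains, in percent of the free monomer charged, or "all alike" when all lie within 1.5 percentage points (theta / alpha / eta / zeta / all alike)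
- monomer in chains at the end, in percent of the free monomer charged, theta
- monomer in chains at the end, in percent of the free monomer charged, alpha
- monomer in chains at the end, in percent of the free monomer charged, eta
- monomer in chains at the end, in percent of the free monomer charged, zeta

- at 35 °C the constants are as listed, elsewhere as the activation energies and enthalpies make them

    pre-initiator → initiator (k1 = 0.031 s⁻¹, Ea1 = 86.0 kJ mol⁻¹)
    living end + transfer agent → dead chain (k2 = 0.27 L mol⁻¹ s⁻¹, Ea2 = 42.0 kJ mol⁻¹)
    free monomer + initiator → living end + monomer in chains (k3 = 0.88 L mol⁻¹ s⁻¹, Ea3 = 52.0 kJ mol⁻¹)
    free monomer → uncatalysed product (k4 = 5.8 × 10⁻⁴ s⁻¹, Ea4 = 99.0 kJ mol⁻¹)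
    monomer in chains + initiator ⇌ isomer of the product + initiator, rate k5*[initiator]*[monomer in chains] forward; the back reaction follows from the equilibrium constant (K5 = 2.3, k5 = 0.47 L mol⁻¹ s⁻¹, Ea5 = 61.0 kJ mol⁻¹, ΔH5 = −24.0 kJ mol⁻¹)
    free monomer + living end → monomer in chains + living end, rate k6*[living end]*[free monomer] (k6 = 0.63 L mol⁻¹ s⁻¹, Ea6 = 41.0 kJ mol⁻¹)
    (constants at 35 °C)

1. In each flask stand free monomer, transfer agent and 0.0200 M of pre-initiator. Pre-initiator opens first-order to initiator, initiator meets free monomer and becomes a living end, and living ends take up free monomer.

2. In flask theta, initiator reacts with free monomer at the cold constant 0.0986 L mol⁻¹ s⁻¹, so initiator has a half-life of 7.03 s. Because this is shorter than the run, my reckoning counts opened pre-initiator as living end at once.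

3. In flask zeta, a living end has a half-life against the transfer agent of 1.43 min. Because this is longer than the run, my reckoning keeps living ends alive.

4. Free monomer then falls pseudo-first-order, with the growth constant times [living end] as its rate constant. The survival share, the fraction of free monomer left by growth, is the exponential of minus three factors multiplied: the growth constant, the pre-initiator charge, and the time less the opened fraction over the opening constant. Uncatalysed loss stays outside it.

5. In flask zeta my reckoning gives 66.2 % for the survival share. Flask theta, with opening constant 0.0498 min⁻¹ and growth constant 0.112 L mol⁻¹ s⁻¹, gives 99.7 %. Flask alpha gives 95.1 %. Flask eta, with what opened in the hot stretch carried on at the cold growth constant, gives 94.3 %. So, with a survival share lower than in the other flasks, I expect flask zeta to stand highest, with about 33.8 % of its free monomer taken up by growth in this reckoning.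

6. Do not touch the thermostat. From coldest to hottest flask the opening constant grows 37.3-fold, more than the 5.6-fold of the growth constant.

The forecast names zeta, with 0.31 % for theta, 4.6 % for alpha, 5.5 % for eta and 30.5 % for zeta, and its zeta figure lies below my 33.8 %. Its grounds include “the transfer agent only modestly trimming the living ends”.

The simulation gives zeta as highest, with 0.312 % in theta, 4.63 % in alpha, 5.63 % in eta and 29.4 % in zeta. The forecast's choice stands, and its percentages hold within their ranges.

In flask theta at 0.500 min, initiator has a half-life of 0.12 min by its reaction with free monomer, far shorter than the 8.4 min of a living end against the transfer agent. At the end of flask theta, [initiator] stands at 1.62 × 10⁻⁴ M beside [living end] at 7.82 × 10⁻⁴ M. Flask zeta ends with 67.6 % free monomer against the survival share of 66.2 %.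

A flask like theta kept at 30 °C has opening constant 1.07 min⁻¹ and survival share 79.9 %. Computed, that flask holds 80.2 % free monomer and 18.1 % monomer in chains.

The numbers of this flask were set for the occasion; what happens was integrated by code.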